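**Retrosynthetic overview**
1. The target is fisetinidol-(4α→6)-fisetinidol-(4α→6)-catechin-(8→4α)-fisetinidol, every unit (2R,3S). No ring is built: the four pyran rings come intact from (+)-taxifolin (three 5-deoxy units) and (+)-catechin. Bonds are formed in the order C4(D)–C8, C4(B)–C6, C4(A)–C6(B).
2. Key disconnection (used three times): interflavan C4–C(aryl) bond ⇒ nucleophilic arene + C4 enolonium (α-keto cation) made by Ag(I) two-electron oxidation of a (2R)-flavan-3-one enol. Two natively nucleophilic carbons are joined.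
3. Each new 3-ketone is trapped in the same pot as its C3=C4 enol triflate, which erases C4 and blocks over-oxidation. 6-Bromo caps on the ketones used for units D and A give regiocontrol.
4. End game: the triflates are reduced to three 4-aryl-flav-3-enes, then one triple hydroboration–oxidation anti to each 2-aryl sets all six C3/C4 centres (2,3-trans-3,4-trans). Hydride reduction of 4-arylflavan-3-ones is expected to place 3-OH cis to the aryl groups, so it is not used. Global hydrogenolysis removes 14 Bn and 2 Br.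
5. Ketone: taxifolin → 7,3',4'-tri-O-benzyl → 5-OTf → 5-H → C4 deoxygenation → C3 oxidation.

Assumption: common reagents (BnBr, PhNTf2, NBS, AgBF4, KHMDS and the like) are commercial and are not numbered. C4 of the non-isolated ketones 11, 13 and 15 is left undefined because it is erased in the same pot.

**Step 1**
Reactants: 1 (+)-taxifolin
Product: 2 7,3',4'-tri-O-benzyltaxifolin
Conditions: BnBr (3.2 equiv), K2CO3, DMF, 0 °C→rt
Reagents that add atoms: benzyl bromide BrCc1ccccc1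
Why: Williamson etherification in which the C4=O-chelated 5-OH and the secondary 3-OH are the least reactive hydroxyls and stay free, leaving C2/C3 untouched.

**Step 2**
Reactants: 2 7,3',4'-tri-O-benzyltaxifolin
Product: 3 7,3',4'-tri-O-benzyltaxifolin 5-O-triflate
Conditions: PhNTf2, Et3N, DMAP (cat.), CH2Cl2, rt
Reagents that add atoms: N-phenyl-bis(trifluoromethanesulfonimide) O=S(=O)(N(c1ccccc1)S(=O)(=O)C(F)(F)F)C(F)(F)F
Why: phenol-selective O-triflation, since the triflimide transfers Tf to the phenoxide but not to the secondary alcohol.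

**Step 3**
Reactants: 3 7,3',4'-tri-O-benzyltaxifolin 5-O-triflate
Product: 4 7,3',4'-tri-O-benzylfustin
Conditions: Pd(OAc)2 (cat.), dppf, HCO2H, Et3N, DMF, 70 °C
Reagents that add atoms: none
Why: Pd-catalysed formate reduction of an aryl triflate (Cacchi reduction) removes the 5-oxygen while benzyl ethers and the trans-2,3 stereocentres are untouched.

**Step 4**
Reactants: 4 7,3',4'-tri-O-benzylfustin
Product: 6 7,3',4'-tri-O-benzylfisetinidol, via flavan-3,4-diol 5 (not isolated)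
Conditions: NaBH4, THF/MeOH, 0 °C; then Et3SiH, TFA, CH2Cl2, −20 °C→0 °C
Reagents that add atoms: none
Why: carbonyl reduction followed by ionic hydrogenation (Kursanov–Parnes) of the 7-O-stabilised benzylic C4 carbinol, with excess silane outcompeting self-condensation and C2/C3 of taxifolin carried over unchanged as (2R,3S).

**Step 5**
Reactants: 6 7,3',4'-tri-O-benzylfisetinidol
Product: 7 (2R)-7-benzyloxy-2-[3,4-bis(benzyloxy)phenyl]chroman-3-one
Conditions: Dess–Martin periodinane, wet CH2Cl2, rt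
Reagents that add atoms: none
Why: Dess–Martin oxidation under neutral conditions, which for benzylated flavan-3-ols gives the 3-ketone without epimerising C2.

**Step 6**
Reactants: 7 (2R)-7-benzyloxy-2-[3,4-bis(benzyloxy)phenyl]chroman-3-one
Product: 8 (2R)-7-benzyloxy-6-bromo-2-[3,4-bis(benzyloxy)phenyl]chroman-3-one
Conditions: NBS (1.0 equiv), MeCN, −30 °C→0 °C
Reagents that add atoms: N-bromosuccinimide O=C1CCC(=O)N1Br
Why: electrophilic aromatic bromination at C6 (para to O1, ortho to 7-OBn) of the resorcinol-diether ring, expected to be faster than uncatalysed α-bromination of the ketone or attack on the catechol-diether ring.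

**Step 7**
Reactants: 9 (+)-catechin
Product: 10 3,5,7,3',4'-penta-O-benzylcatechin
Conditions: NaH, BnBr, DMF, 0 °C→rt
Reagents that add atoms: benzyl bromide BrCc1ccccc1
Why: exhaustive Williamson O-benzylation, which also removes the free 3-OH that would interfere with the later base and triflating steps.

**Step 8**
Reactants: 8 (2R)-7-benzyloxy-6-bromo-2-[3,4-bis(benzyloxy)phenyl]chroman-3-one; 10 3,5,7,3',4'-penta-O-benzylcatechin (2.5 equiv)
Product: 12 dimer enol triflate (unit D 3-triflyloxy-flav-3-ene bonded C4→C8 to penta-O-benzylcatechin), via dimer ketone 11 (not isolated)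
Conditions: AgBF4 (2.2 equiv), THF, 0 °C→rt; then KHMDS, PhNTf2, THF, −78 °C→0 °C
Reagents that add atoms: N-phenyl-bis(trifluoromethanesulfonimide) O=S(=O)(N(c1ccccc1)S(=O)(=O)C(F)(F)F)C(F)(F)F
Why: Ag(I)-mediated oxidative α-arylation of a flavan-3-one (a reaction type known for per-O-methyl 3-oxocatechin with tetra-O-methylcatechin), in which two-electron oxidation of the C3–C4 enol gives the enolonium that catechin C8 captures in a Friedel–Crafts step, after which the C4 enolate is O-triflated so that no new stereocentre remains and C2 is untouched.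

**Step 9**
Reactants: 7 (2R)-7-benzyloxy-2-[3,4-bis(benzyloxy)phenyl]chroman-3-one (added slowly); 12 dimer enol triflate (1.5 equiv)
Product: 14 trimer bis(enol triflate) (unit B at catechin C6, unit D at C8), via trimer ketone 13 (not isolated)
Conditions: AgBF4 (2.2 equiv), THF, 0 °C→rt; then KHMDS, PhNTf2, THF, −78 °C→0 °C
Reagents that add atoms: N-phenyl-bis(trifluoromethanesulfonimide) O=S(=O)(N(c1ccccc1)S(=O)(=O)C(F)(F)F)C(F)(F)F
Why: Proposed new method: the same Ag(I) enolonium arylation applied to the flanked C6 of an 8-substituted per-benzyl catechin, reasoned from C6 being the only free position on the most electron-rich ring, from the enolonium being flat at C3/C4 and so slimmer than a 3-oxygenated flavan-4-yl cation, and from slow addition of 7 limiting its self-condensation, the closest known reactions being the Ag(I) oxidative flavan-3-one/catechin coupling and C6 Friedel–Crafts couplings of 8-halo-capped benzylated catechins.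

**Step 10**
Reactants: 8 (2R)-7-benzyloxy-6-bromo-2-[3,4-bis(benzyloxy)phenyl]chroman-3-one (2 equiv); 14 trimer bis(enol triflate)
Product: 16 tetramer tris(enol triflate), via tetramer ketone 15 (not isolated)
Conditions: AgBF4, THF, 0 °C→rt; then KHMDS, PhNTf2, THF, −78 °C→0 °C
Reagents that add atoms: N-phenyl-bis(trifluoromethanesulfonimide) O=S(=O)(N(c1ccccc1)S(=O)(=O)C(F)(F)F)C(F)(F)F
Why: the same Ag(I) oxidative enolonium arylation followed by enol triflation, now at C6 of unit B (para to O1, ortho to 7-OBn), the only unhindered activated position because unit D and ketone 8 are bromo-capped and the catechin ring is fully substituted.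

**Step 11**
Reactants: 16 tetramer tris(enol triflate)
Product: 17 tetramer tris(flav-3-ene)
Conditions: Pd(OAc)2 (cat.), PPh3, HCO2H, Et3N, DMF, 60 °C
Reagents that add atoms: none
Why: Pd-catalysed formate reduction of vinyl triflates (Cacchi reduction) gives the three 4-aryl-2H-chromenes, with the electron-rich hindered aryl bromides expected to survive and C2 untouched.

**Step 12**
Reactants: 17 tetramer tris(flav-3-ene)
Product: 18 tetradeca-O-benzyl dibromo tetraflavanoid triol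
Conditions: BH3·THF, THF, 0 °C→rt; then NaOH, H2O2, 0 °C
Reagents that add atoms: hydrogen peroxide OO
Why: hydroboration–oxidation (known to convert flav-3-enes into 2,3-trans-flavan-3-ols), in which syn H–B addition anti to each C2 aryl with boron on C3 gives 3-OH trans to the 2-aryl and H-4 cis to 3-OH, that is 2,3-trans-3,4-trans in all three units ((3S,4R) in A, (3S,4S) in B and D).

**Step 13**
Reactants: 18 tetradeca-O-benzyl dibromo tetraflavanoid triol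
Product: 19 CNP0263622.1
Conditions: H2 (1 atm), Pd(OH)2/C, Et3N, THF/MeOH/H2O, rt
Reagents that add atoms: none
Why: global hydrogenolysis of fourteen benzyl ethers and hydrodebromination of the two aryl bromide caps, with no stereocentre affected.

**Compound list**
1 | (+)-taxifolin, (2R,3R)-dihydroquercetin | O=C1c2c(O)cc(O)cc2O[C@H](c2ccc(O)c(O)c2)[C@H]1O | starting material
2 | (2R,3R)-7-benzyloxy-2-[3,4-bis(benzyloxy)phenyl]-3,5-dihydroxychroman-4-one | O=C1c2c(O)cc(OCc3ccccc3)cc2O[C@H](c2ccc(OCc3ccccc3)c(OCc3ccccc3)c2)[C@H]1O | intermediate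
3 | (2R,3R)-7-benzyloxy-2-[3,4-bis(benzyloxy)phenyl]-3-hydroxy-4-oxochroman-5-yl triflate | O=C1c2c(OS(=O)(=O)C(F)(F)F)cc(OCc3ccccc3)cc2O[C@H](c2ccc(OCc3ccccc3)c(OCc3ccccc3)c2)[C@H]1O | intermediate
4 | (2R,3R)-7-benzyloxy-2-[3,4-bis(benzyloxy)phenyl]-3-hydroxychroman-4-one (tri-O-benzylfustin) | O=C1c2ccc(OCc3ccccc3)cc2O[C@H](c2ccc(OCc3ccccc3)c(OCc3ccccc3)c2)[C@H]1O | intermediate
5 | (2R,3S,4R)-7-benzyloxy-2-[3,4-bis(benzyloxy)phenyl]chroman-3,4-diol (not isolated) | O[C@@H]1c2ccc(OCc3ccccc3)cc2O[C@H](c2ccc(OCc3ccccc3)c(OCc3ccccc3)c2)[C@H]1O | intermediate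
6 | (2R,3S)-7-benzyloxy-2-[3,4-bis(benzyloxy)phenyl]chroman-3-ol (tri-O-benzylfisetinidol) | C(c1ccccc1)Oc1ccc2c(c1)O[C@H](c1ccc(OCc3ccccc3)c(OCc3ccccc3)c1)[C@@H](O)C2 | intermediate
7 | (2R)-7-benzyloxy-2-[3,4-bis(benzyloxy)phenyl]chroman-3-one | C(c1ccccc1)Oc1ccc2c(c1)O[C@H](c1ccc(OCc3ccccc3)c(OCc3ccccc3)c1)C(=O)C2 | intermediate
8 | (2R)-7-benzyloxy-6-bromo-2-[3,4-bis(benzyloxy)phenyl]chroman-3-one | C(c1ccccc1)Oc1c(Br)cc2c(c1)O[C@H](c1ccc(OCc3ccccc3)c(OCc3ccccc3)c1)C(=O)C2 | intermediate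
9 | (+)-catechin, (2R,3S) | Oc1cc(O)c2c(c1)O[C@H](c1ccc(O)c(O)c1)[C@@H](O)C2 | starting material
10 | (2R,3S)-3,5,7-tris(benzyloxy)-2-[3,4-bis(benzyloxy)phenyl]chroman (penta-O-benzylcatechin) | C(c1ccccc1)Oc1cc(OCc3ccccc3)c2c(c1)O[C@H](c1ccc(OCc3ccccc3)c(OCc3ccccc3)c1)[C@@H](OCc1ccccc1)C2 | intermediate
11 | dimer ketone (not isolated): penta-O-benzylcatechin bearing at C8 the (2R,4RS)-7-benzyloxy-6-bromo-2-[3,4-bis(benzyloxy)phenyl]-3-oxochroman-4-yl group | c1c(OCc3ccccc3)c2c(c(C3c4cc(Br)c(OCc5ccccc5)cc4O[C@H](c4ccc(OCc5ccccc5)c(OCc5ccccc5)c4)C3=O)c1OCc1ccccc1)O[C@H](c1ccc(OCc3ccccc3)c(OCc3ccccc3)c1)[C@@H](OCc1ccccc1)C2 | intermediate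
12 | dimer enol triflate: (2R)-7-benzyloxy-6-bromo-2-[3,4-bis(benzyloxy)phenyl]-4-[(2R,3S)-penta-O-benzylcatechin-8-yl]-2H-chromen-3-yl triflate | c1c(OCc3ccccc3)c2c(c(C3=C(OS(=O)(=O)C(F)(F)F)[C@@H](c4ccc(OCc5ccccc5)c(OCc5ccccc5)c4)Oc4cc(OCc5ccccc5)c(Br)cc34)c1OCc1ccccc1)O[C@H](c1ccc(OCc3ccccc3)c(OCc3ccccc3)c1)[C@@H](OCc1ccccc1)C2 | intermediate
13 | trimer ketone (not isolated): 12 bearing at catechin C6 the (2R,4RS)-7-benzyloxy-2-[3,4-bis(benzyloxy)phenyl]-3-oxochroman-4-yl group | c1cc2c(cc1OCc1ccccc1)O[C@H](c1ccc(OCc3ccccc3)c(OCc3ccccc3)c1)C(=O)C2c1c(OCc3ccccc3)c2c(c(C3=C(OS(=O)(=O)C(F)(F)F)[C@@H](c4ccc(OCc5ccccc5)c(OCc5ccccc5)c4)Oc4cc(OCc5ccccc5)c(Br)cc34)c1OCc1ccccc1)O[C@H](c1ccc(OCc3ccccc3)c(OCc3ccccc3)c1)[C@@H](OCc1ccccc1)C2 | intermediate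
14 | trimer bis(enol triflate): penta-O-benzylcatechin bearing at C6 the (2R)-7-benzyloxy-2-[3,4-bis(benzyloxy)phenyl]-3-triflyloxy-2H-chromen-4-yl group and at C8 its 6-bromo analogue | c1cc2c(cc1OCc1ccccc1)O[C@H](c1ccc(OCc3ccccc3)c(OCc3ccccc3)c1)C(OS(=O)(=O)C(F)(F)F)=C2c1c(OCc3ccccc3)c2c(c(C3=C(OS(=O)(=O)C(F)(F)F)[C@@H](c4ccc(OCc5ccccc5)c(OCc5ccccc5)c4)Oc4cc(OCc5ccccc5)c(Br)cc34)c1OCc1ccccc1)O[C@H](c1ccc(OCc3ccccc3)c(OCc3ccccc3)c1)[C@@H](OCc1ccccc1)C2 | intermediate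
15 | tetramer ketone (not isolated): 14 bearing at C6 of unit B the (2R,4RS)-7-benzyloxy-6-bromo-2-[3,4-bis(benzyloxy)phenyl]-3-oxochroman-4-yl group | C(c1ccccc1)Oc1c(Br)cc2c(c1)O[C@H](c1ccc(OCc3ccccc3)c(OCc3ccccc3)c1)C(=O)C2c1cc2c(cc1OCc1ccccc1)O[C@H](c1ccc(OCc3ccccc3)c(OCc3ccccc3)c1)C(OS(=O)(=O)C(F)(F)F)=C2c1c(OCc3ccccc3)c2c(c(C3=C(OS(=O)(=O)C(F)(F)F)[C@@H](c4ccc(OCc5ccccc5)c(OCc5ccccc5)c4)Oc4cc(OCc5ccccc5)c(Br)cc34)c1OCc1ccccc1)O[C@H](c1ccc(OCc3ccccc3)c(OCc3ccccc3)c1)[C@@H](OCc1ccccc1)C2 | intermediate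
16 | tetramer tris(enol triflate): units A, B and D as (2R)-3-triflyloxy-2H-chromenes, linked A C4→B C6, B C4→catechin C6, D C4→catechin C8 | C(c1ccccc1)Oc1c(Br)cc2c(c1)O[C@H](c1ccc(OCc3ccccc3)c(OCc3ccccc3)c1)C(OS(=O)(=O)C(F)(F)F)=C2c1cc2c(cc1OCc1ccccc1)O[C@H](c1ccc(OCc3ccccc3)c(OCc3ccccc3)c1)C(OS(=O)(=O)C(F)(F)F)=C2c1c(OCc3ccccc3)c2c(c(C3=C(OS(=O)(=O)C(F)(F)F)[C@@H](c4ccc(OCc5ccccc5)c(OCc5ccccc5)c4)Oc4cc(OCc5ccccc5)c(Br)cc34)c1OCc1ccccc1)O[C@H](c1ccc(OCc3ccccc3)c(OCc3ccccc3)c1)[C@@H](OCc1ccccc1)C2 | intermediate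
17 | tetramer tris(flav-3-ene): as 16 with each OTf replaced by H (three (2S)-4-aryl-2H-chromene units; same spatial arrangement at C2) | C(c1ccccc1)Oc1c(Br)cc2c(c1)O[C@H](c1ccc(OCc3ccccc3)c(OCc3ccccc3)c1)C=C2c1cc2c(cc1OCc1ccccc1)O[C@H](c1ccc(OCc3ccccc3)c(OCc3ccccc3)c1)C=C2c1c(OCc3ccccc3)c2c(c(C3=C[C@@H](c4ccc(OCc5ccccc5)c(OCc5ccccc5)c4)Oc4cc(OCc5ccccc5)c(Br)cc34)c1OCc1ccccc1)O[C@H](c1ccc(OCc3ccccc3)c(OCc3ccccc3)c1)[C@@H](OCc1ccccc1)C2 | intermediate
18 | 6-bromo-tri-O-benzylfisetinidol-(4α→6)-tri-O-benzylfisetinidol-(4α→6)-[6-bromo-tri-O-benzylfisetinidol-(4α→8)]-penta-O-benzylcatechin; A (2R,3S,4R), B (2R,3S,4S), D (2R,3S,4S), catechin (2R,3S) | C(c1ccccc1)Oc1c(Br)cc2c(c1)O[C@H](c1ccc(OCc3ccccc3)c(OCc3ccccc3)c1)[C@@H](O)[C@@H]2c1cc2c(cc1OCc1ccccc1)O[C@H](c1ccc(OCc3ccccc3)c(OCc3ccccc3)c1)[C@@H](O)[C@@H]2c1c(OCc3ccccc3)c2c(c([C@@H]3c4cc(Br)c(OCc5ccccc5)cc4O[C@H](c4ccc(OCc5ccccc5)c(OCc5ccccc5)c4)[C@H]3O)c1OCc1ccccc1)O[C@H](c1ccc(OCc3ccccc3)c(OCc3ccccc3)c1)[C@@H](OCc1ccccc1)C2 | intermediate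
19 | CNP0263622.1, fisetinidol-(4α→6)-fisetinidol-(4α→6)-catechin-(8→4α)-fisetinidol; A (2R,3S,4R), B (2R,3S,4S), D (2R,3S,4S), catechin (2R,3S) | Oc1ccc2c(c1)O[C@H](c1ccc(O)c(O)c1)[C@@H](O)[C@@H]2c1cc2c(cc1O)O[C@H](c1ccc(O)c(O)c1)[C@@H](O)[C@@H]2c1c(O)c2c(c([C@@H]3c4ccc(O)cc4O[C@H](c4ccc(O)c(O)c4)[C@H]3O)c1O)O[C@H](c1ccc(O)c(O)c1)[C@@H](O)C2 | target

**Totals**
Total step count: 13. Longest linear sequence: 12 steps (steps 1–6, then 8–13).

**Three steps most likely to fail**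

Step 9 (arylation at the flanked C6; the uncapped ketone 7 can also attack itself, and the 2H-chromene unit already present could act as a hydride donor). The fallback sets out from 7. It is converted with TMSOTf/Et3N (CH2Cl2, −78 °C) into (2R)-7-benzyloxy-2-[3,4-bis(benzyloxy)phenyl]-3-(trimethylsilyloxy)-2H-chromene F1. F1 is turned completely into a discrete iodine(III) enolonium with PhI(OAc)2/BF3·OEt2 at −78 °C before any nucleophile is present, so no free ketone remains to self-condense and the electrophile can be used in excess. Compound 12 is then added. This gives trimer ketone 13, where the route is rejoined (enol triflation to 14).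

Step 12 (three hindered hydroborations at once; facial selectivity and β-aryloxyborane elimination are the concerns). The fallback sets out from 17. Stoichiometric OsO4/pyridine adds syn, anti to each 2-aryl, to give the tris(3β,4β-diol) hexaol F2. The three secondary 3-OH groups are silylated with iPr2SiHCl/imidazole to the tris(3-O-diisopropylsilyl) ether F3. BF3·OEt2 (CH2Cl2, −78 °C) ionises each doubly benzylic tertiary C4–OH and the tethered Si–H delivers hydride to C4 on the face of the C3 oxygen, giving the tris(3-O-fluorodiisopropylsilyl) ether F4 with the 3,4-trans arrangement. TBAF then returns to 18.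

Step 8 (Ag(I) may fail to oxidise the less electron-rich 5-deoxy enol, or may oxidise toward C2). The fallback sets out from 8. Regitz diazo transfer (p-ABSA, Et3N, MeCN, 0 °C) gives (2R)-7-benzyloxy-6-bromo-2-[3,4-bis(benzyloxy)phenyl]-4-diazochroman-3-one F5. A gold(I)-phosphite catalyst then turns F5 into an electrophilic α-oxo carbenoid (a non-oxidative enolonium equivalent) that functionalises C8–H of 10. This gives dimer ketone 11, where the route is rejoined (enol triflation to 12).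

**Further compounds**
F1 | step 9 | (2R)-7-benzyloxy-2-[3,4-bis(benzyloxy)phenyl]-3-(trimethylsilyloxy)-2H-chromene | C(c1ccccc1)Oc1ccc2c(c1)O[C@H](c1ccc(OCc3ccccc3)c(OCc3ccccc3)c1)C(O[Si](C)(C)C)=C2
F2 | step 12 | hexaol: 18 carrying an additional 4-OH (cis to 3-OH, 4-aryl α) in units A, B and D | C(c1ccccc1)Oc1c(Br)cc2c(c1)O[C@H](c1ccc(OCc3ccccc3)c(OCc3ccccc3)c1)[C@@H](O)[C@]2(O)c1cc2c(cc1OCc1ccccc1)O[C@H](c1ccc(OCc3ccccc3)c(OCc3ccccc3)c1)[C@@H](O)[C@]2(O)c1c(OCc3ccccc3)c2c(c([C@]3(O)c4cc(Br)c(OCc5ccccc5)cc4O[C@H](c4ccc(OCc5ccccc5)c(OCc5ccccc5)c4)[C@H]3O)c1OCc1ccccc1)O[C@H](c1ccc(OCc3ccccc3)c(OCc3ccccc3)c1)[C@@H](OCc1ccccc1)C2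
F3 | step 12 | tris(3-O-diisopropylsilyl) ether of hexaol F2 (tertiary 4-OH groups free) | C(c1ccccc1)Oc1c(Br)cc2c(c1)O[C@H](c1ccc(OCc3ccccc3)c(OCc3ccccc3)c1)[C@@H](O[SiH](C(C)C)C(C)C)[C@]2(O)c1cc2c(cc1OCc1ccccc1)O[C@H](c1ccc(OCc3ccccc3)c(OCc3ccccc3)c1)[C@@H](O[SiH](C(C)C)C(C)C)[C@]2(O)c1c(OCc3ccccc3)c2c(c([C@]3(O)c4cc(Br)c(OCc5ccccc5)cc4O[C@H](c4ccc(OCc5ccccc5)c(OCc5ccccc5)c4)[C@H]3O[SiH](C(C)C)C(C)C)c1OCc1ccccc1)O[C@H](c1ccc(OCc3ccccc3)c(OCc3ccccc3)c1)[C@@H](OCc1ccccc1)C2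
F4 | step 12 | tris(3-O-fluorodiisopropylsilyl) ether of 18 | C(c1ccccc1)Oc1c(Br)cc2c(c1)O[C@H](c1ccc(OCc3ccccc3)c(OCc3ccccc3)c1)[C@@H](O[Si](F)(C(C)C)C(C)C)[C@@H]2c1cc2c(cc1OCc1ccccc1)O[C@H](c1ccc(OCc3ccccc3)c(OCc3ccccc3)c1)[C@@H](O[Si](F)(C(C)C)C(C)C)[C@@H]2c1c(OCc3ccccc3)c2c(c([C@@H]3c4cc(Br)c(OCc5ccccc5)cc4O[C@H](c4ccc(OCc5ccccc5)c(OCc5ccccc5)c4)[C@H]3O[Si](F)(C(C)C)C(C)C)c1OCc1ccccc1)O[C@H](c1ccc(OCc3ccccc3)c(OCc3ccccc3)c1)[C@@H](OCc1ccccc1)C2
F5 | step 8 | (2R)-7-benzyloxy-6-bromo-2-[3,4-bis(benzyloxy)phenyl]-4-diazochroman-3-one | C(c1ccccc1)Oc1c(Br)cc2c(c1)O[C@H](c1ccc(OCc3ccccc3)c(OCc3ccccc3)c1)C(=O)C2=[N+]=[N-]
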